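## Retrosynthetic overview

1. Ring C (the phenol ring) is added last. Its C5 allyl group comes from a para-Claisen rearrangement of the O2-allyl ether, and its oxygens from SNAr of the ring B phenol 18 on 2-fluoro-6-methoxybenzaldehyde followed by Dakin oxidation (CHO to OH).
2. Phenol 18 (rings A and B) arises by the same para-Claisen move. The ring B O2-allyl ether protects that oxygen while ring A is built (it is stable to acid, base, hydride and peracid), then becomes the ring B C5 allyl group and frees O2.
3. The ring A allyl group (C1) is derived from a C1 ester by reduction, bromination and copper-catalysed vinyl Grignard coupling; the C3 methoxy group comes from a C3 phenol.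
4. The strategy rests on this feature: ring A carries C4–O–ring B next to C3–OMe and para to the allyl carbon C1. A 3-aryloxyfuran (supplying C3, C4, C5, C6) and methyl propiolate (supplying C1, C2) give exactly this pattern after Diels–Alder reaction and opening of the oxygen bridge.
5. Furyl ether 7 comes from o-vanillin (allylation, Baeyer–Villiger) and 3-bromofuran. Ring order: ring B is bought as o-vanillin, ring A is the only ring formed (step 4), ring C is bought as the fluoroaldehyde.

Key step: step 4

Remark on the chemistry: ring A is the terminal 4-allyl-2-methoxyphenoxy ring (C1 allyl, C3 OMe, C4 O), ring B the central ring and ring C the phenol ring. The target has no stereocenter; the transient compounds 9, 16, 17, 24 and 25 are racemic.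

## Route

Step 1
Reactants: 1 o-vanillin (2-hydroxy-3-methoxybenzaldehyde); 2 allyl bromide
Product: 3 2-(allyloxy)-3-methoxybenzaldehyde
Conditions: K2CO3, DMF, 50 °C
Reagents that add atoms: none
Why: Williamson ether synthesis, in which the phenoxide of 1 is alkylated by the primary allylic bromide while the aldehyde is inert to K2CO3.

Step 2
Reactants: 3 2-(allyloxy)-3-methoxybenzaldehyde
Product: 5 2-(allyloxy)-3-methoxyphenol, via aryl formate 4 (not isolated)
Conditions: mCPBA (1.2 equiv), CH2Cl2, 0 °C to rt; NaHCO3 wash; then K2CO3 (cat.), MeOH, rt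
Reagents that add atoms: mCPBA (3-chloroperoxybenzoic acid), OOC(=O)c1cccc(Cl)c1
Why: Baeyer–Villiger (Dakin-type) oxidation of an ortho-alkoxybenzaldehyde, in which the electron-rich aryl group migrates to oxygen while the inductively deactivated allyl ether alkene should react far more slowly with the peracid, followed by methanolysis of formate 4.

Step 3
Reactants: 5 2-(allyloxy)-3-methoxyphenol; 6 3-bromofuran
Product: 7 3-[2-(allyloxy)-3-methoxyphenoxy]furan
Conditions: 6 (2.5 equiv), CuI (10 mol%), N,N-dimethylglycine hydrochloride (30 mol%), Cs2CO3, dioxane, 100 °C, sealed tube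
Reagents that add atoms: none
Why: Ullmann-type copper-catalysed C–O coupling of a phenol with a heteroaryl bromide under amino acid ligand conditions, with the volatile bromide in excess in a closed vessel, the allyl ether inert to CuI and Cs2CO3, and the acid-sensitive product purified on base-washed silica.

Step 4
Reactants: 7 3-[2-(allyloxy)-3-methoxyphenoxy]furan; 8 methyl propiolate
Product: 10 methyl 4-[2-(allyloxy)-3-methoxyphenoxy]-3-hydroxybenzoate, via oxanorbornadiene 9 (not isolated)
Conditions: 8 (5 equiv), toluene, 80 °C, sealed tube; evaporate; then CSA (10 mol%), CH2Cl2, 0 °C to rt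
Reagents that add atoms: none
Why: The 3-aryloxy group makes the furan an enol-ether-type diene with C2 as its nucleophilic terminus, so a thermal normal-demand Diels–Alder reaction joins furan C2 to the unsubstituted carbon of methyl propiolate and furan C5 to the ester-bearing carbon to give oxanorbornadiene 9; the closest known reaction type is the cycloaddition of 3-alkoxyfurans with acetylenic esters followed by acid isomerization of the 7-oxanorbornadiene to a phenol. Ring A is closed by this concerted suprafacial (4+2) cycloaddition, which forms both new C–C bonds (ring A C2–C3 and C6–C1), and the six-membered carbocycle is left when the oxygen bridge is cut. With acid the bridge C–O bond at the former furan C5 ionizes, because that cation is an allyl cation stabilized by the aryloxy group, whereas the alternative cation would sit next to the ester; the oxygen therefore stays on the former furan C2 and loss of its proton aromatizes the ring. No stereocenter survives, since the two bridgehead centres of racemic 9 become aromatic carbons. The step needs regioselectivity twice, in the cycloaddition (ester para to C–OAr) and in the bridge opening (OH ortho to C–OAr), and both follow from the single 3-aryloxy donor; a minor regioisomeric adduct would open to a hydrogen-bonded salicylate that should be separable by chromatography. The allyl ether is inert to the dienophile and to catalytic acid, which is why it is the protecting group on the ring B oxygen.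

Step 5
Reactants: 10 methyl 4-[2-(allyloxy)-3-methoxyphenoxy]-3-hydroxybenzoate
Product: 11 methyl 4-[2-(allyloxy)-3-methoxyphenoxy]-3-methoxybenzoate
Conditions: MeI, K2CO3, DMF, rt
Reagents that add atoms: iodomethane, CI
Why: Williamson O-methylation of the ring A phenol sets the C3 methoxy group, and the methyl ester and allyl ether are untouched by K2CO3.

Step 6
Reactants: 11 methyl 4-[2-(allyloxy)-3-methoxyphenoxy]-3-methoxybenzoate
Product: 12 {4-[2-(allyloxy)-3-methoxyphenoxy]-3-methoxyphenyl}methanol
Conditions: LiAlH4, THF, 0 °C
Reagents that add atoms: none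
Why: Hydride reduction of the aryl ester to the benzylic alcohol, under which the ethers and the isolated alkene do not react.

Step 7
Reactants: 12 {4-[2-(allyloxy)-3-methoxyphenoxy]-3-methoxyphenyl}methanol
Product: 13 2-(allyloxy)-1-[4-(bromomethyl)-2-methoxyphenoxy]-3-methoxybenzene
Conditions: CBr4, PPh3, CH2Cl2, 0 °C
Reagents that add atoms: carbon tetrabromide, BrC(Br)(Br)Br
Why: Appel reaction, in which bromide displaces the alkoxyphosphonium ion under neutral conditions that suit the electron-rich benzylic bromide, to be used at once.

Step 8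
Reactants: 13 2-(allyloxy)-1-[4-(bromomethyl)-2-methoxyphenoxy]-3-methoxybenzene; 14 vinylmagnesium bromide
Product: 15 2-(allyloxy)-1-(4-allyl-2-methoxyphenoxy)-3-methoxybenzene
Conditions: CH2=CHMgBr (1.5 equiv), CuI (10 mol%), THF, −40 to 0 °C
Reagents that add atoms: none
Why: Copper-catalysed Kumada-type coupling of a benzylic bromide with an alkenyl Grignard reagent forms the ring A allyl group; at low temperature the benzylic bromide should react far faster than the allyl aryl ether, and copper is chosen because zerovalent palladium would ionize that ether.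

Step 9
Reactants: 15 2-(allyloxy)-1-(4-allyl-2-methoxyphenoxy)-3-methoxybenzene
Product: 18 4-allyl-2-(4-allyl-2-methoxyphenoxy)-6-methoxyphenol, via ortho-dienone 16 (not isolated), via para-dienone 17 (not isolated)
Conditions: PhNEt2, 195 °C, Ar
Reagents that add atoms: none
Why: Aromatic para-Claisen rearrangement: both ortho positions of the ring B allyl ether carry oxygen substituents, so the ortho-dienone from the first [3,3] shift (16, or its regioisomer at the aryloxy carbon) cannot enolize, a Cope [3,3] shift moves the allyl group to C5 (17), and tautomerization gives the phenol.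

Step 10
Reactants: 18 4-allyl-2-(4-allyl-2-methoxyphenoxy)-6-methoxyphenol; 19 2-fluoro-6-methoxybenzaldehyde
Product: 20 2-[4-allyl-2-(4-allyl-2-methoxyphenoxy)-6-methoxyphenoxy]-6-methoxybenzaldehyde
Conditions: 19 (1.5 equiv), K2CO3, DMF, 110 °C
Reagents that add atoms: none
Why: Nucleophilic aromatic substitution (addition–elimination), in which the phenoxide of 18 displaces fluoride ortho to the formyl group that stabilizes the Meisenheimer intermediate, K2CO3 being too weak a base to move the allyl double bonds into conjugation.

Step 11
Reactants: 20 2-[4-allyl-2-(4-allyl-2-methoxyphenoxy)-6-methoxyphenoxy]-6-methoxybenzaldehyde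
Product: 22 2-[4-allyl-2-(4-allyl-2-methoxyphenoxy)-6-methoxyphenoxy]-6-methoxyphenol, via aryl formate 21 (not isolated)
Conditions: 30% H2O2, H2SO4 (cat.), MeOH, rt
Reagents that add atoms: hydrogen peroxide, OO
Why: Acid-catalysed Dakin oxidation, in which the hydroperoxide adduct of the aldehyde rearranges with aryl migration favoured by the two ortho oxygen donors and formate 21 is methanolysed in the flask; H2O2 without a peracid should leave the two allyl groups untouched.

Step 12
Reactants: 22 2-[4-allyl-2-(4-allyl-2-methoxyphenoxy)-6-methoxyphenoxy]-6-methoxyphenol; 2 allyl bromide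
Product: 23 5-allyl-2-[2-(allyloxy)-3-methoxyphenoxy]-1-(4-allyl-2-methoxyphenoxy)-3-methoxybenzene
Conditions: K2CO3, DMF, 50 °C
Reagents that add atoms: none
Why: Williamson ether synthesis on the ring C phenol, which is hindered but readily alkylated by the small, reactive allyl bromide.

Step 13
Reactants: 23 5-allyl-2-[2-(allyloxy)-3-methoxyphenoxy]-1-(4-allyl-2-methoxyphenoxy)-3-methoxybenzene
Product: 26 4-allyl-2-[4-allyl-2-(4-allyl-2-methoxyphenoxy)-6-methoxyphenoxy]-6-methoxyphenol (target), via ortho-dienone 24 (not isolated), via para-dienone 25 (not isolated)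
Conditions: PhNEt2, 195 °C, Ar
Reagents that add atoms: none
Why: Aromatic para-Claisen rearrangement as in step 9: with both ortho positions of ring C blocked by oxygen substituents, the allyl group passes by two [3,3] shifts to C5 and tautomerization frees the C2 hydroxyl, while the two C-allyl groups and the diaryl ethers are thermally inert.

## Compound list

1 | o-vanillin (2-hydroxy-3-methoxybenzaldehyde) | COc1cccc(C=O)c1O | starting material
2 | allyl bromide | C=CCBr | starting material
3 | 2-(allyloxy)-3-methoxybenzaldehyde | C=CCOc1c(OC)cccc1C=O | intermediate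
4 | 2-(allyloxy)-3-methoxyphenyl formate (not isolated) | C=CCOc1c(OC)cccc1OC=O | intermediate
5 | 2-(allyloxy)-3-methoxyphenol | C=CCOc1c(O)cccc1OC | intermediate
6 | 3-bromofuran | Brc1ccoc1 | starting material
7 | 3-[2-(allyloxy)-3-methoxyphenoxy]furan | C=CCOc1c(OC)cccc1Oc1ccoc1 | intermediate
8 | methyl propiolate | C#CC(=O)OC | starting material
9 | methyl 5-[2-(allyloxy)-3-methoxyphenoxy]-7-oxabicyclo[2.2.1]hepta-2,5-diene-2-carboxylate (racemic, one enantiomer drawn; not isolated) | COC(=O)C1=C[C@@H]2O[C@H]1C=C2Oc1cccc(OC)c1OCC=C | intermediate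
10 | methyl 4-[2-(allyloxy)-3-methoxyphenoxy]-3-hydroxybenzoate | COC(=O)c1ccc(Oc2cccc(OC)c2OCC=C)c(O)c1 | intermediate
11 | methyl 4-[2-(allyloxy)-3-methoxyphenoxy]-3-methoxybenzoate | COC(=O)c1ccc(Oc2cccc(OC)c2OCC=C)c(OC)c1 | intermediate
12 | {4-[2-(allyloxy)-3-methoxyphenoxy]-3-methoxyphenyl}methanol | OCc1ccc(Oc2cccc(OC)c2OCC=C)c(OC)c1 | intermediate
13 | 2-(allyloxy)-1-[4-(bromomethyl)-2-methoxyphenoxy]-3-methoxybenzene | BrCc1ccc(Oc2cccc(OC)c2OCC=C)c(OC)c1 | intermediate
14 | vinylmagnesium bromide (CH2=CHMgBr, THF solution) | C=C[Mg]Br | starting material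
15 | 2-(allyloxy)-1-(4-allyl-2-methoxyphenoxy)-3-methoxybenzene | C=CCc1ccc(Oc2cccc(OC)c2OCC=C)c(OC)c1 | intermediate
16 | 6-allyl-2-(4-allyl-2-methoxyphenoxy)-6-methoxycyclohexa-2,4-dien-1-one (racemic; not isolated) | C=CCC1(OC)C=CC=C(Oc2ccc(CC=C)cc2OC)C1=O | intermediate
17 | 4-allyl-2-(4-allyl-2-methoxyphenoxy)-6-methoxycyclohexa-2,5-dien-1-one (racemic; not isolated) | C=CCC1C=C(OC)C(=O)C(Oc2ccc(CC=C)cc2OC)=C1 | intermediate
18 | 4-allyl-2-(4-allyl-2-methoxyphenoxy)-6-methoxyphenol (dehydrodieugenol B) | C=CCc1ccc(Oc2cc(CC=C)cc(OC)c2O)c(OC)c1 | intermediate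
19 | 2-fluoro-6-methoxybenzaldehyde | COc1cccc(F)c1C=O | starting material
20 | 2-[4-allyl-2-(4-allyl-2-methoxyphenoxy)-6-methoxyphenoxy]-6-methoxybenzaldehyde | C=CCc1ccc(Oc2cc(CC=C)cc(OC)c2Oc2cccc(OC)c2C=O)c(OC)c1 | intermediate
21 | 2-[4-allyl-2-(4-allyl-2-methoxyphenoxy)-6-methoxyphenoxy]-6-methoxyphenyl formate (not isolated) | C=CCc1ccc(Oc2cc(CC=C)cc(OC)c2Oc2cccc(OC)c2OC=O)c(OC)c1 | intermediate
22 | 2-[4-allyl-2-(4-allyl-2-methoxyphenoxy)-6-methoxyphenoxy]-6-methoxyphenol | C=CCc1ccc(Oc2cc(CC=C)cc(OC)c2Oc2cccc(OC)c2O)c(OC)c1 | intermediate
23 | 5-allyl-2-[2-(allyloxy)-3-methoxyphenoxy]-1-(4-allyl-2-methoxyphenoxy)-3-methoxybenzene | C=CCc1ccc(Oc2cc(CC=C)cc(OC)c2Oc2cccc(OC)c2OCC=C)c(OC)c1 | intermediate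
24 | 6-allyl-2-[4-allyl-2-(4-allyl-2-methoxyphenoxy)-6-methoxyphenoxy]-6-methoxycyclohexa-2,4-dien-1-one (racemic; not isolated) | C=CCC1(OC)C=CC=C(Oc2c(OC)cc(CC=C)cc2Oc2ccc(CC=C)cc2OC)C1=O | intermediate
25 | 4-allyl-2-[4-allyl-2-(4-allyl-2-methoxyphenoxy)-6-methoxyphenoxy]-6-methoxycyclohexa-2,5-dien-1-one (racemic; not isolated) | C=CCC1C=C(OC)C(=O)C(Oc2c(OC)cc(CC=C)cc2Oc2ccc(CC=C)cc2OC)=C1 | intermediate
26 | 4-allyl-2-[4-allyl-2-(4-allyl-2-methoxyphenoxy)-6-methoxyphenoxy]-6-methoxyphenol (CNP0153774.0) | C=CCc1ccc(Oc2cc(CC=C)cc(OC)c2Oc2cc(CC=C)cc(OC)c2O)c(OC)c1 | target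

## Step count and risks

Total step count: 13. Longest linear sequence: 13 steps (1 to 26); every other starting material enters this single chain.

Steps most likely to fail:

Step 4. The aryloxy group is a weaker donor than an alkoxy group, so the cycloaddition may be slow. The furan could then be lost to conjugate addition at C2 or to polymerization of the propiolate, and regiocontrol in the cycloaddition may be incomplete. The fallback leaves the furan logic and makes the ring A ether by known substitution chemistry; it sets out from phenol 5 and comes back at benzylic alcohol 12. Phenol 5 is condensed with commercial 4-fluoro-3-methoxybenzaldehyde (COc1cc(C=O)ccc1F; K2CO3, DMF, 120 °C; substitution of fluoride para to the formyl group) to give 4-[2-(allyloxy)-3-methoxyphenoxy]-3-methoxybenzaldehyde F1. NaBH4 in MeOH at 0 °C then reduces F1 to 12.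

Step 3. Oxidative addition of the electron-rich 3-bromofuran to copper may be slow, the volatile bromide may be lost, and the aryloxyfuran may decompose on prolonged heating. The fallback turns the polarity of the furan partner around; it sets out from phenol 5 and comes back at furyl ether 7. Chan–Lam oxidative coupling of 5 with commercial furan-3-boronic acid (OB(O)c1ccoc1; Cu(OAc)2, pyridine, 4 Å molecular sieves, CH2Cl2, air, rt) should give 7 at room temperature. This fallback makes no compound outside the list (F0).

Step 10. Substitution may stall because the phenoxide of 18 is flanked by two ortho substituents and the fluoroarene is only activated by one formyl group. Forcing the temperature risks base-induced migration of the allyl double bonds. The fallback forms the ether on a doubly activated electrophile and brings the methoxy group in afterwards; it sets out from phenol 18 and comes back at aldehyde 20. Phenol 18 and commercial 2,6-difluorobenzaldehyde (O=Cc1c(F)cccc1F; K2CO3, DMF, 60 °C) should give 2-[4-allyl-2-(4-allyl-2-methoxyphenoxy)-6-methoxyphenoxy]-6-fluorobenzaldehyde F2. Its remaining fluoride, still ortho to the formyl group, is then displaced by NaOMe (MeOH/THF, 60 °C) to give 20.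

## Further compounds

F1 | step 4 | 4-[2-(allyloxy)-3-methoxyphenoxy]-3-methoxybenzaldehyde | O=Cc1ccc(Oc2cccc(OC)c2OCC=C)c(OC)c1
F0 | step 3 | none | none
F2 | step 10 | 2-[4-allyl-2-(4-allyl-2-methoxyphenoxy)-6-methoxyphenoxy]-6-fluorobenzaldehyde | C=CCc1ccc(Oc2cc(CC=C)cc(OC)c2Oc2cccc(F)c2C=O)c(OC)c1
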